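**Overview** (flavone numbering: O1, C2–C4, C4a, C5–C8, C8a; ring B primed; MOM = methoxymethyl)

- Cuts: the two prenyl–oxygen bonds at O3 and O4' first, then C4–C4a of the pyranone (the strategic cut), then the vinyl ether bond O1–C2, and last C2–C3 of the three-carbon unit.
- Forward: rings A and B are bought as benzene rings. Ring A is trimmed to a 2-methoxy-3,5-dioxygenated phenol, ring B is built into an α-benzyloxy-β-chlorocinnamate, the halves are joined at O1–C2, and ring C is the only ring formed, by C4–C4a cycloacylation.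
- Enabling feature: in ring A, C8a (which carries O1) lies between C8, blocked by the methoxy group, and C4a, which is free, ortho to O1 and O5 and para to O7. Once O1–C2 exists the acyl carbon C4 can reach only C4a, so no 6-methoxy/8-methoxy ambiguity can arise.
- Protecting groups: O3 and O4' carry benzyl through the cationic ring closure and are prenylated afterwards; O5 and O7 carry MOM, removed last under mild acid.
- Stereochemistry: the target has no stereocentre and its prenyl alkenes have no E/Z isomers. The one racemic centre made on the way (step 6) becomes sp2 in step 7, and the acrylate geometry is erased in step 10.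

Key step: step 10

Assumption: acrylates 11 to 14 are drawn as the E isomers (chlorine or aryloxy cis to the carbonyl group), but either isomer or a mixture is expected and is carried forward.

**Route**

Step 1
Reactants: 1 2,4,6-trihydroxybenzaldehyde
Product: 2 2-hydroxy-4,6-bis(methoxymethoxy)benzaldehyde
Conditions: MOMCl (2.2 equiv), i-Pr2NEt, CH2Cl2, 0 °C to rt
Reagents that add atoms: chloromethyl methyl ether (MOMCl), COCCl
Why: Williamson-type O-alkylation with two equivalents of MOMCl should take the para hydroxyl and one ortho hydroxyl, because the remaining ortho hydroxyl is locked in a hydrogen bond to the formyl oxygen and is the least nucleophilic (chelation-controlled selective protection of a polyhydroxybenzaldehyde).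

Step 2
Reactants: 2 2-hydroxy-4,6-bis(methoxymethoxy)benzaldehyde
Product: 3 2-(benzyloxy)-4,6-bis(methoxymethoxy)benzaldehyde
Conditions: BnBr, K2CO3, DMF, 60 °C
Reagents that add atoms: benzyl bromide, BrCc1ccccc1
Why: Williamson etherification under more forcing conditions alkylates the chelated phenol, which places a hydrogenolysable group, orthogonal to MOM, on the oxygen that later becomes O1.

Step 3
Reactants: 3 2-(benzyloxy)-4,6-bis(methoxymethoxy)benzaldehyde
Product: 5 2-(benzyloxy)-4,6-bis(methoxymethoxy)phenol, via aryl formate 4 (not isolated)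
Conditions: mCPBA, CH2Cl2, 0 °C to rt; wash with aq. Na2S2O3/NaHCO3; then K2CO3 (cat.), MeOH, 0 °C, under argon
Reagents that add atoms: 3-chloroperoxybenzoic acid (mCPBA), OOC(=O)c1cccc(Cl)c1
Why: Baeyer–Villiger oxidation of an electron-rich benzaldehyde goes with aryl migration (Dakin-type), and base-catalysed methanolysis of the resulting formate 4 uncovers a phenol at the carbon that becomes C8.

Step 4
Reactants: 5 2-(benzyloxy)-4,6-bis(methoxymethoxy)phenol
Product: 6 1-(benzyloxy)-2-methoxy-3,5-bis(methoxymethoxy)benzene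
Conditions: MeI, K2CO3, acetone, 40 °C
Reagents that add atoms: iodomethane, CI
Why: Williamson methylation of the only free hydroxyl installs the 8-methoxy group while its two neighbours are still differentiated as benzyl and MOM ethers.

Step 5
Reactants: 6 1-(benzyloxy)-2-methoxy-3,5-bis(methoxymethoxy)benzene
Product: 7 2-methoxy-3,5-bis(methoxymethoxy)phenol
Conditions: H2 (1 atm), 10% Pd/C, EtOAc, rt
Reagents that add atoms: none
Why: Hydrogenolysis of the aryl benzyl ether over palladium on carbon leaves the MOM acetals and the methyl ether untouched and frees only the future O1.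

Step 6
Reactants: 8 methyl 2-(benzyloxy)acetate; 9 4-(benzyloxy)benzoyl chloride
Product: 10 methyl 2-(benzyloxy)-3-[4-(benzyloxy)phenyl]-3-oxopropanoate (racemic)
Conditions: 8 (2.1 equiv), LiN(SiMe3)2 (2.1 equiv), THF, −78 °C; then 9 (1.0 equiv), −78 to −30 °C; aq. NH4Cl
Reagents that add atoms: none
Why: Crossed Claisen condensation in which the preformed lithium enolate of the glycolate ester is C-acylated by the non-enolisable aroyl chloride, the second equivalent of enolate deprotonating the more acidic β-keto ester so that it is not acylated again, and the new stereocentre is left racemic because it becomes sp2 in step 7.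

Step 7
Reactants: 10 methyl 2-(benzyloxy)-3-[4-(benzyloxy)phenyl]-3-oxopropanoate
Product: 11 methyl (E)-2-(benzyloxy)-3-[4-(benzyloxy)phenyl]-3-chloroprop-2-enoate
Conditions: (COCl)2, DMF, CH2Cl2, 0 °C to 40 °C
Reagents that add atoms: oxalyl chloride, O=C(Cl)C(Cl)=O
Why: The chloroiminium (Vilsmeier) salt formed from oxalyl chloride and DMF activates the enol oxygen as a leaving group and chloride replaces it by addition–elimination, the standard deoxychlorination of a β-keto ester to a β-chloroacrylate, the geometry of which need not be controlled.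

Step 8
Reactants: 7 2-methoxy-3,5-bis(methoxymethoxy)phenol; 11 methyl (E)-2-(benzyloxy)-3-[4-(benzyloxy)phenyl]-3-chloroprop-2-enoate
Product: 12 methyl (E)-2-(benzyloxy)-3-[4-(benzyloxy)phenyl]-3-[2-methoxy-3,5-bis(methoxymethoxy)phenoxy]prop-2-enoate
Conditions: Cs2CO3, degassed DMF, 70 °C
Reagents that add atoms: none
Why: Nucleophilic vinylic substitution by addition–elimination, in which the caesium phenoxide adds to the β-carbon of the β-chloroacrylate to give an ester enolate that expels chloride, which forms the O1–C2 bond before any bond to a ring-A carbon is made.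

Step 9
Reactants: 12 methyl (E)-2-(benzyloxy)-3-[4-(benzyloxy)phenyl]-3-[2-methoxy-3,5-bis(methoxymethoxy)phenoxy]prop-2-enoate
Product: 13 (E)-2-(benzyloxy)-3-[4-(benzyloxy)phenyl]-3-[2-methoxy-3,5-bis(methoxymethoxy)phenoxy]prop-2-enoic acid
Conditions: LiOH·H2O, THF/MeOH/H2O, 40 °C; then 1 M HCl to pH 4 at 0 °C
Reagents that add atoms: lithium hydroxide, [Li+].[OH-]
Why: Saponification of the methyl ester by hydroxide (acyl–oxygen cleavage), with cold acidification only to about pH 4 so that the MOM acetals and the push–pull acrylic acid, which is prone to protodecarboxylation in strong acid, survive.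

Step 10
Reactants: 13 (E)-2-(benzyloxy)-3-[4-(benzyloxy)phenyl]-3-[2-methoxy-3,5-bis(methoxymethoxy)phenoxy]prop-2-enoic acid
Product: 15 3-(benzyloxy)-2-[4-(benzyloxy)phenyl]-8-methoxy-5,7-bis(methoxymethoxy)-4H-chromen-4-one, via mixed trifluoroacetic anhydride 14 (not isolated)
Conditions: (CF3CO)2O (2 equiv), CH2Cl2 (0.02 M), 0 °C to rt; quench with cold aq. NaHCO3
Reagents that add atoms: none
Why: Trifluoroacetic anhydride turns the acid into mixed anhydride 14, which ionises to an acylium ion stabilised as a vinylogous oxocarbenium ion by O1 and ring B, and because the C2–C3 bond of this ion has little double-bond character either alkene isomer of 13 can bring the acyl carbon C4 over ring A, where C4a attacks and loss of the proton restores the aromatic ring and delivers the pyranone at its final oxidation level. The closest known reaction type is the intramolecular Friedel–Crafts acylation of β-aryloxycinnamic acids to flavones (Ruhemann flavone synthesis), run here through a mixed anhydride instead of a mineral acid. Ring C (O1–C2–C3–C4–C4a–C8a) is the only ring closed, by formation of C4–C4a in a six-membered closure that is exo at the acyl carbon (6-exo-trig). No stereocentre is formed. The selectivity needed is acylation at C4a and nowhere else, and the substrate secures it: a six-membered transition state starting from O1 reaches only the two carbons ortho to O1, C8 carries the methoxy group (ipso attack there is reversible and leads nowhere), while C4a is free and activated by O1 and O5 (ortho) and O7 (para), far above the unactivated benzyl ring and the ring-B positions meta to O4'. The two equivalents of trifluoroacetic acid released are dilute and cold enough that the MOM acetals should survive, and even loss of the peri 5-O-MOM group would be harmless because a chelated 5-hydroxyl is inert in step 12 and free in the target.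

Step 11
Reactants: 15 3-(benzyloxy)-2-[4-(benzyloxy)phenyl]-8-methoxy-5,7-bis(methoxymethoxy)-4H-chromen-4-one
Product: 16 3-hydroxy-2-(4-hydroxyphenyl)-8-methoxy-5,7-bis(methoxymethoxy)-4H-chromen-4-one
Conditions: H2 (1 atm), 10% Pd/C, EtOAc/THF, rt
Reagents that add atoms: none
Why: Hydrogenolysis over palladium on carbon cleaves both the aryl benzyl ether and the enolic 3-O-benzyl ether, while the C2=C3 bond, which is part of a vinylogous ester within the aromatic pyranone, and the MOM acetals should stay untouched at one atmosphere and room temperature.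

Step 12
Reactants: 16 3-hydroxy-2-(4-hydroxyphenyl)-8-methoxy-5,7-bis(methoxymethoxy)-4H-chromen-4-one; 17 1-bromo-3-methylbut-2-ene (prenyl bromide, 2.4 equiv)
Product: 18 8-methoxy-5,7-bis(methoxymethoxy)-3-[(3-methylbut-2-en-1-yl)oxy]-2-{4-[(3-methylbut-2-en-1-yl)oxy]phenyl}-4H-chromen-4-one
Conditions: K2CO3, DMF, rt
Reagents that add atoms: none
Why: Double Williamson O-alkylation (SN2 at the primary allylic bromide) of the 4'-phenoxide and the acidic enolic 3-hydroxyl, the only free hydroxyls since O5 and O7 are masked, which is why the prenyl groups, unsuited to the cationic step 10 and to hydrogenolysis, are introduced only now.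

Step 13
Reactants: 18 8-methoxy-5,7-bis(methoxymethoxy)-3-[(3-methylbut-2-en-1-yl)oxy]-2-{4-[(3-methylbut-2-en-1-yl)oxy]phenyl}-4H-chromen-4-one
Product: 19 5,7-dihydroxy-8-methoxy-3-[(3-methylbut-2-en-1-yl)oxy]-2-{4-[(3-methylbut-2-en-1-yl)oxy]phenyl}-4H-chromen-4-one (5,7-dihydroxy-8-methoxy-3,4'-diprenyloxyflavone)
Conditions: 2 M aq. HCl, MeOH/THF, rt, monitored and stopped at full conversion
Reagents that add atoms: none
Why: Acid-catalysed acetal cleavage (methanolysis through the methoxymethyl oxocarbenium ion) is much faster than ionisation of an aryl or enol prenyl ether to the prenyl cation, so dilute acid at room temperature should free the 5- and 7-hydroxyls and leave both prenyl ethers and the 8-methoxy group in place, too mildly for Wessely–Moser isomerisation.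

**Compound list**

1 | 2,4,6-trihydroxybenzaldehyde | O=Cc1c(O)cc(O)cc1O | starting material
2 | 2-hydroxy-4,6-bis(methoxymethoxy)benzaldehyde | O=Cc1c(O)cc(OCOC)cc1OCOC | intermediate
3 | 2-(benzyloxy)-4,6-bis(methoxymethoxy)benzaldehyde | O=Cc1c(OCc2ccccc2)cc(OCOC)cc1OCOC | intermediate
4 | 2-(benzyloxy)-4,6-bis(methoxymethoxy)phenyl formate (formed in step 3, not isolated) | O=COc1c(OCc2ccccc2)cc(OCOC)cc1OCOC | intermediate
5 | 2-(benzyloxy)-4,6-bis(methoxymethoxy)phenol | Oc1c(OCc2ccccc2)cc(OCOC)cc1OCOC | intermediate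
6 | 1-(benzyloxy)-2-methoxy-3,5-bis(methoxymethoxy)benzene | COc1c(OCc2ccccc2)cc(OCOC)cc1OCOC | intermediate
7 | 2-methoxy-3,5-bis(methoxymethoxy)phenol | COc1c(O)cc(OCOC)cc1OCOC | intermediate
8 | methyl 2-(benzyloxy)acetate | COC(=O)COCc1ccccc1 | starting material
9 | 4-(benzyloxy)benzoyl chloride | O=C(Cl)c1ccc(OCc2ccccc2)cc1 | starting material
10 | methyl 2-(benzyloxy)-3-[4-(benzyloxy)phenyl]-3-oxopropanoate (racemic) | COC(=O)C(OCc1ccccc1)C(=O)c1ccc(OCc2ccccc2)cc1 | intermediate
11 | methyl (E)-2-(benzyloxy)-3-[4-(benzyloxy)phenyl]-3-chloroprop-2-enoate | COC(=O)/C(OCc1ccccc1)=C(\Cl)c1ccc(OCc2ccccc2)cc1 | intermediate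
12 | methyl (E)-2-(benzyloxy)-3-[4-(benzyloxy)phenyl]-3-[2-methoxy-3,5-bis(methoxymethoxy)phenoxy]prop-2-enoate | COC(=O)/C(OCc1ccccc1)=C(\Oc1cc(OCOC)cc(OCOC)c1OC)c1ccc(OCc2ccccc2)cc1 | intermediate
13 | (E)-2-(benzyloxy)-3-[4-(benzyloxy)phenyl]-3-[2-methoxy-3,5-bis(methoxymethoxy)phenoxy]prop-2-enoic acid | OC(=O)/C(OCc1ccccc1)=C(\Oc1cc(OCOC)cc(OCOC)c1OC)c1ccc(OCc2ccccc2)cc1 | intermediate
14 | (E)-2-(benzyloxy)-3-[4-(benzyloxy)phenyl]-3-[2-methoxy-3,5-bis(methoxymethoxy)phenoxy]prop-2-enoic trifluoroacetic anhydride (formed in step 10, not isolated) | O=C(OC(=O)C(F)(F)F)/C(OCc1ccccc1)=C(\Oc1cc(OCOC)cc(OCOC)c1OC)c1ccc(OCc2ccccc2)cc1 | intermediate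
15 | 3-(benzyloxy)-2-[4-(benzyloxy)phenyl]-8-methoxy-5,7-bis(methoxymethoxy)-4H-chromen-4-one | COCOc1cc(OCOC)c2c(=O)c(OCc3ccccc3)c(-c3ccc(OCc4ccccc4)cc3)oc2c1OC | intermediate
16 | 3-hydroxy-2-(4-hydroxyphenyl)-8-methoxy-5,7-bis(methoxymethoxy)-4H-chromen-4-one | COCOc1cc(OCOC)c2c(=O)c(O)c(-c3ccc(O)cc3)oc2c1OC | intermediate
17 | 1-bromo-3-methylbut-2-ene (prenyl bromide) | CC(C)=CCBr | starting material
18 | 8-methoxy-5,7-bis(methoxymethoxy)-3-[(3-methylbut-2-en-1-yl)oxy]-2-{4-[(3-methylbut-2-en-1-yl)oxy]phenyl}-4H-chromen-4-one | COCOc1cc(OCOC)c2c(=O)c(OCC=C(C)C)c(-c3ccc(OCC=C(C)C)cc3)oc2c1OC | intermediate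
19 | 5,7-dihydroxy-8-methoxy-3-[(3-methylbut-2-en-1-yl)oxy]-2-{4-[(3-methylbut-2-en-1-yl)oxy]phenyl}-4H-chromen-4-one | COc1c(O)cc(O)c2c(=O)c(OCC=C(C)C)c(-c3ccc(OCC=C(C)C)cc3)oc12 | target

**Step count and risks**

Total step count: 13 steps.
Longest linear sequence: 11 steps (steps 1 to 5 and 8 to 13, from 1). The acrylate arm (steps 6 and 7) joins at step 8.

The three steps most likely to fail:

1. Step 8 (aryl vinyl ether by vinylic substitution). Process at risk: addition of the ortho-substituted phenoxide to a tetrasubstituted β-carbon, which the α-benzyloxy group both shields and deactivates, may be slower than oxidative decay of the phenoxide or its attack at the ester. Fallback, setting out from phenol 7 and coming back to the route at 16: the α-oxygen is left out of the acceptor and O3 is introduced after ring closure. Commercial 1-(benzyloxy)-4-ethynylbenzene is lithiated (n-BuLi) and trapped with methyl chloroformate to give methyl 3-[4-(benzyloxy)phenyl]prop-2-ynoate F1. Base-mediated oxa-Michael addition of 7 (K2CO3, DMF) should give methyl (Z)-3-[4-(benzyloxy)phenyl]-3-[2-methoxy-3,5-bis(methoxymethoxy)phenoxy]prop-2-enoate F2. Saponification as in step 9 gives the corresponding acrylic acid F3, and treatment as in step 10 passes through its mixed trifluoroacetic anhydride F4 to 2-[4-(benzyloxy)phenyl]-8-methoxy-5,7-bis(methoxymethoxy)-4H-chromen-4-one F5, the parent case of the Ruhemann flavone synthesis. Dimethyldioxirane in acetone/CH2Cl2 should epoxidise C2=C3 to the racemic flavone 2,3-epoxide F6, which a trace of p-TsOH opens to 2-[4-(benzyloxy)phenyl]-3-hydroxy-8-methoxy-5,7-bis(methoxymethoxy)-4H-chromen-4-one F7. Hydrogenolysis of its single benzyl ether (H2, Pd/C) then gives 16.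

2. Step 10 (cycloacylation). Process at risk: acid-induced loss of the MOM acetals before the ring has closed, followed by O-trifluoroacetylation that lowers the nucleophilicity of ring A, or diversion of the activated acid by protodecarboxylation. Fallback, setting out from phenol 7 (with acid chloride 9) and coming back at 15: ring C is closed at O1–C2 with base only, which is still unambiguous because 7 has a single free hydroxyl and a single free ortho carbon. The bromomagnesium phenoxide of 7 (EtMgBr, toluene) is acylated at that ortho carbon with benzyloxyacetyl chloride (chelation-directed ortho-acylation) to give 2-(benzyloxy)-1-[2-hydroxy-3-methoxy-4,6-bis(methoxymethoxy)phenyl]ethan-1-one F8. Heating this ketone with 9 and DBU in pyridine should bring about O-aroylation to 2-[2-(benzyloxy)acetyl]-6-methoxy-3,5-bis(methoxymethoxy)phenyl 4-(benzyloxy)benzoate F9, Baker–Venkataraman acyl shift to 2-(benzyloxy)-1-[4-(benzyloxy)phenyl]-3-[2-hydroxy-3-methoxy-4,6-bis(methoxymethoxy)phenyl]propane-1,3-dione F10, and base-induced cyclodehydration to 15. Acid is avoided throughout so that the second ortho oxygen stays protected and no 6-methoxy isomer can form.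

3. Step 13 (final deprotection). Process at risk: acid-induced ionisation of the prenyl ethers, with loss of prenyl or its transfer to C6, at a rate that competes with acetal cleavage. Fallback, setting out from 15 and coming back at 19: the acetals are exchanged for a base-labile group before the prenyl groups are present. Methanolic HCl removes both MOM groups from 15, with the benzyl ethers stable, to give 3-(benzyloxy)-2-[4-(benzyloxy)phenyl]-5,7-dihydroxy-8-methoxy-4H-chromen-4-one F11. Pivaloyl chloride with Et3N acylates only the non-chelated 7-hydroxyl to give 3-(benzyloxy)-2-[4-(benzyloxy)phenyl]-5-hydroxy-8-methoxy-4-oxo-4H-chromen-7-yl pivalate F12. Hydrogenolysis (H2, Pd/C) gives 3,5-dihydroxy-2-(4-hydroxyphenyl)-8-methoxy-4-oxo-4H-chromen-7-yl pivalate F13. Prenylation with 17 and K2CO3 in acetone alkylates O3 and O4' while the chelated 5-hydroxyl stays free, giving 5-hydroxy-8-methoxy-3-[(3-methylbut-2-en-1-yl)oxy]-2-{4-[(3-methylbut-2-en-1-yl)oxy]phenyl}-4-oxo-4H-chromen-7-yl pivalate F14. K2CO3 in methanol at rt then removes the pivalate and gives 19 without any acid.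

**Further compounds**

F1 | step 8 | methyl 3-[4-(benzyloxy)phenyl]prop-2-ynoate | COC(=O)C#Cc1ccc(OCc2ccccc2)cc1
F2 | step 8 | methyl (Z)-3-[4-(benzyloxy)phenyl]-3-[2-methoxy-3,5-bis(methoxymethoxy)phenoxy]prop-2-enoate | COC(=O)/C=C(\Oc1cc(OCOC)cc(OCOC)c1OC)c1ccc(OCc2ccccc2)cc1
F3 | step 8 | (Z)-3-[4-(benzyloxy)phenyl]-3-[2-methoxy-3,5-bis(methoxymethoxy)phenoxy]prop-2-enoic acid | OC(=O)/C=C(\Oc1cc(OCOC)cc(OCOC)c1OC)c1ccc(OCc2ccccc2)cc1
F4 | step 8 | (Z)-3-[4-(benzyloxy)phenyl]-3-[2-methoxy-3,5-bis(methoxymethoxy)phenoxy]prop-2-enoic trifluoroacetic anhydride | O=C(OC(=O)C(F)(F)F)/C=C(\Oc1cc(OCOC)cc(OCOC)c1OC)c1ccc(OCc2ccccc2)cc1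
F5 | step 8 | 2-[4-(benzyloxy)phenyl]-8-methoxy-5,7-bis(methoxymethoxy)-4H-chromen-4-one | COCOc1cc(OCOC)c2c(=O)cc(-c3ccc(OCc4ccccc4)cc3)oc2c1OC
F6 | step 8 | 2-[4-(benzyloxy)phenyl]-2,3-epoxy-8-methoxy-5,7-bis(methoxymethoxy)chroman-4-one (racemic, one enantiomer drawn) | O=C1c2c(OCOC)cc(OCOC)c(OC)c2O[C@@]2(c3ccc(OCc4ccccc4)cc3)O[C@@H]12
F7 | step 8 | 2-[4-(benzyloxy)phenyl]-3-hydroxy-8-methoxy-5,7-bis(methoxymethoxy)-4H-chromen-4-one | COCOc1cc(OCOC)c2c(=O)c(O)c(-c3ccc(OCc4ccccc4)cc3)oc2c1OC
F8 | step 10 | 2-(benzyloxy)-1-[2-hydroxy-3-methoxy-4,6-bis(methoxymethoxy)phenyl]ethan-1-one | COc1c(O)c(C(=O)COCc2ccccc2)c(OCOC)cc1OCOC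
F9 | step 10 | 2-[2-(benzyloxy)acetyl]-6-methoxy-3,5-bis(methoxymethoxy)phenyl 4-(benzyloxy)benzoate | COc1c(OC(=O)c2ccc(OCc3ccccc3)cc2)c(C(=O)COCc2ccccc2)c(OCOC)cc1OCOC
F10 | step 10 | 2-(benzyloxy)-1-[4-(benzyloxy)phenyl]-3-[2-hydroxy-3-methoxy-4,6-bis(methoxymethoxy)phenyl]propane-1,3-dione (racemic) | COc1c(O)c(C(=O)C(OCc2ccccc2)C(=O)c2ccc(OCc3ccccc3)cc2)c(OCOC)cc1OCOC
F11 | step 13 | 3-(benzyloxy)-2-[4-(benzyloxy)phenyl]-5,7-dihydroxy-8-methoxy-4H-chromen-4-one | COc1c(O)cc(O)c2c(=O)c(OCc3ccccc3)c(-c3ccc(OCc4ccccc4)cc3)oc12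
F12 | step 13 | 3-(benzyloxy)-2-[4-(benzyloxy)phenyl]-5-hydroxy-8-methoxy-4-oxo-4H-chromen-7-yl pivalate | COc1c(OC(=O)C(C)(C)C)cc(O)c2c(=O)c(OCc3ccccc3)c(-c3ccc(OCc4ccccc4)cc3)oc12
F13 | step 13 | 3,5-dihydroxy-2-(4-hydroxyphenyl)-8-methoxy-4-oxo-4H-chromen-7-yl pivalate | COc1c(OC(=O)C(C)(C)C)cc(O)c2c(=O)c(O)c(-c3ccc(O)cc3)oc12
F14 | step 13 | 5-hydroxy-8-methoxy-3-[(3-methylbut-2-en-1-yl)oxy]-2-{4-[(3-methylbut-2-en-1-yl)oxy]phenyl}-4-oxo-4H-chromen-7-yl pivalate | COc1c(OC(=O)C(C)(C)C)cc(O)c2c(=O)c(OCC=C(C)C)c(-c3ccc(OCC=C(C)C)cc3)oc12
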